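**Retrosynthetic overview**
- Target 17 comes from its hepta-allyl derivative 16 by one palladium-catalysed deallylation; 16 is cut at the cinnamate C=C into ring B aldehyde 11 and phosphonoacetate 15 of allyl-protected (R)-danshensu.
- The strategy rests on the adjacent C2 (aryloxy carbon, α to the carboxyl) and C3 (benzylic carbinol on ring C): at the β-keto ester oxidation level C2 is configurationally labile, so a ketoreductase can reduce the C3 ketone of racemic 9 and fix both centres at once as (2R,3R)-10.
- Racemic 9 is cut at the C2–O bond into ring B phenol 8 (aldehyde masked as a cyclic acetal) and α-chloro-β-keto ester 5; 5 comes from acetophenone 2 by Claisen condensation with diallyl carbonate and chlorination.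
- No ring is formed: rings A (danshensu catechol), B (caffeoyl ring) and C (catechol on C3) come from the starting materials, and the third stereocentre is bought with (R)-danshensu.

Key step: step 7

Remark: C1–C3 number the propanoic acid chain and (2R,3R) is the anti isomer in the zigzag drawing of the C1–C2–C3–aryl chain; (R)-danshensu is taken as the free acid, and its sodium salt should behave the same in step 9.

**Step 1**
Reactants: 1 3',4'-dihydroxyacetophenone
Product: 2 3',4'-bis(allyloxy)acetophenone
Conditions: allyl bromide (2.5 equiv), K2CO3, DMF, 50 °C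
Reagents that add atoms: allyl bromide, C=CCBr
Why: Williamson ether synthesis on both phenoxides, which under carbonate are far more nucleophilic than the ketone enolate, so only O-allylation is expected.

**Step 2**
Reactants: 2 3',4'-bis(allyloxy)acetophenone; 3 diallyl carbonate
Product: 4 allyl 3-[3,4-bis(allyloxy)phenyl]-3-oxopropanoate
Conditions: NaH (2.5 equiv), THF, reflux; then aq. HCl, 0 °C
Reagents that add atoms: none
Why: Crossed Claisen condensation in which the methyl ketone enolate is C-acylated by the non-enolisable carbonate and the equilibrium is pulled through by deprotonation of the β-keto ester, the aryl allyl ethers being inert to NaH.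

**Step 3**
Reactants: 4 allyl 3-[3,4-bis(allyloxy)phenyl]-3-oxopropanoate
Product: 5 allyl 3-[3,4-bis(allyloxy)phenyl]-2-chloro-3-oxopropanoate (racemic)
Conditions: N-chlorosuccinimide (1.05 equiv), Mg(ClO4)2 (10 mol%), EtOAc, 0 °C → rt
Reagents that add atoms: N-chlorosuccinimide, O=C1CCC(=O)N1Cl
Why: Electrophilic α-chlorination of the magnesium-chelated enol, which should outpace attack of the mild N–Cl reagent on the allyl alkenes or the acyl-deactivated ring, one equivalent limiting dichlorination; the new C2 centre is racemic, as intended.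

**Step 4**
Reactants: 6 3,4-dihydroxybenzaldehyde
Product: 7 3-(allyloxy)-4-hydroxybenzaldehyde
Conditions: NaH (2.2 equiv), DMSO, rt; allyl bromide (1.0 equiv), rt; then aq. HCl
Reagents that add atoms: allyl bromide, C=CCBr
Why: Regioselective Williamson alkylation of the catechol dianion, in which the 4-oxide is delocalised into the para formyl group so that the single equivalent of allyl bromide should be taken by the more nucleophilic 3-oxide.

**Step 5**
Reactants: 7 3-(allyloxy)-4-hydroxybenzaldehyde
Product: 8 2-(allyloxy)-4-(5,5-dimethyl-1,3-dioxan-2-yl)phenol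
Conditions: 2,2-dimethylpropane-1,3-diol (1.5 equiv), p-TsOH·H2O (1 mol%), toluene, reflux, Dean–Stark; Et3N quench
Reagents that add atoms: 2,2-dimethylpropane-1,3-diol, OCC(C)(C)CO
Why: Acid-catalysed acetalisation driven by azeotropic removal of water, the neopentyl acetal being chosen because it should survive carbonate, silica gel and a day in pH 7.5 buffer where a dimethyl acetal of this electron-rich aldehyde would be expected to hydrolyse, and because masking the formyl group closes off Darzens and Knoevenagel pathways in step 6.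

**Step 6**
Reactants: 5 allyl 3-[3,4-bis(allyloxy)phenyl]-2-chloro-3-oxopropanoate; 8 2-(allyloxy)-4-(5,5-dimethyl-1,3-dioxan-2-yl)phenol
Product: 9 allyl 2-[2-(allyloxy)-4-(5,5-dimethyl-1,3-dioxan-2-yl)phenoxy]-3-[3,4-bis(allyloxy)phenyl]-3-oxopropanoate (racemic)
Conditions: K2CO3 (1.5 equiv), acetone, 50 °C
Reagents that add atoms: none
Why: Williamson-type SN2 O-alkylation of the phenoxide by the chloride activated by two flanking carbonyl groups, chloride rather than bromide being used to suppress halophilic attack; the C2 centre formed is racemic and labile, so no stereocontrol is needed.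

**Step 7**
Reactants: 9 allyl 2-[2-(allyloxy)-4-(5,5-dimethyl-1,3-dioxan-2-yl)phenoxy]-3-[3,4-bis(allyloxy)phenyl]-3-oxopropanoate (racemic)
Product: 10 allyl (2R,3R)-2-[2-(allyloxy)-4-(5,5-dimethyl-1,3-dioxan-2-yl)phenoxy]-3-[3,4-bis(allyloxy)phenyl]-3-hydroxypropanoate
Conditions: NADPH-dependent ketoreductase ((2R,3R)-selective variant chosen from a stereocomplementary panel, purified), NADP+ (cat.), iPrOH (15% v/v), DMSO (10% v/v), K2HPO4/KH2PO4 buffer (0.1 M, pH 7.5), MgSO4 (2 mM), 30 °C
Reagents that add atoms: none
Why: At pH 7.5 the C2–H of 9, flanked by the aryl ketone, the allyl ester and the aryloxy oxygen, should exchange through the enol faster than the ketone is reduced, so both enantiomers feed the one (2R) form that the enzyme accepts; this is the known ketoreductase dynamic reductive kinetic resolution of α-substituted β-keto esters. The enzyme transfers hydride from NADPH, which it regenerates from isopropanol, to the Si face of the C3 carbonyl (priorities O > C2 > aryl), forming the C3–H bond with 3R configuration. No ring is closed; C2 is set by the enzyme's choice of substrate enantiomer and C3 by the face of hydride delivery, both fixed by the binding pocket, which is why the catalyst is picked from a panel of stereocomplementary variants. After reduction C2–H is no longer doubly activated, so the anti (2R,3R) pair is configurationally stable. The step must touch only the aryl ketone: the masked aldehyde cannot compete as a carbonyl substrate, isopropanol recycling keeps the pH constant for the acetal, and a purified enzyme free of esterase activity should spare the allyl ester.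

**Step 8**
Reactants: 10 allyl (2R,3R)-2-[2-(allyloxy)-4-(5,5-dimethyl-1,3-dioxan-2-yl)phenoxy]-3-[3,4-bis(allyloxy)phenyl]-3-hydroxypropanoate
Product: 11 allyl (2R,3R)-2-[2-(allyloxy)-4-formylphenoxy]-3-[3,4-bis(allyloxy)phenyl]-3-hydroxypropanoate
Conditions: aq. HCl (0.5 M), THF, 0 °C → rt
Reagents that add atoms: water, O
Why: Acid-catalysed acetal hydrolysis through the aryl-stabilised dioxocarbenium ion, which should be much faster than ionisation of the C3 carbinol, whose cation is destabilised by the aryloxy- and ester-bearing C2, so both stereocentres and the allyl ester are expected to be untouched.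

**Step 9**
Reactants: 12 (R)-danshensu, (2R)-3-(3,4-dihydroxyphenyl)-2-hydroxypropanoic acid
Product: 13 allyl (2R)-3-[3,4-bis(allyloxy)phenyl]-2-hydroxypropanoate
Conditions: allyl bromide (3.5 equiv), K2CO3, DMF, rt
Reagents that add atoms: allyl bromide, C=CCBr
Why: Williamson alkylation of the carboxylate and the two phenoxides; carbonate deprotonates neither the secondary alcohol nor the α-C–H, so the hydroxyl stays free and the (R) centre is not touched.

**Step 10**
Reactants: 13 allyl (2R)-3-[3,4-bis(allyloxy)phenyl]-2-hydroxypropanoate; 14 diethylphosphonoacetic acid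
Product: 15 allyl (2R)-3-[3,4-bis(allyloxy)phenyl]-2-{[2-(diethoxyphosphoryl)acetyl]oxy}propanoate
Conditions: DCC (1.2 equiv), DMAP (cat.), CH2Cl2, 0 °C → rt
Reagents that add atoms: none
Why: Steglich esterification of the secondary alcohol, in which the C–O bond at the stereocentre is not broken, so the (R) configuration is retained.

**Step 11**
Reactants: 11 allyl (2R,3R)-2-[2-(allyloxy)-4-formylphenoxy]-3-[3,4-bis(allyloxy)phenyl]-3-hydroxypropanoate; 15 allyl (2R)-3-[3,4-bis(allyloxy)phenyl]-2-{[2-(diethoxyphosphoryl)acetyl]oxy}propanoate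
Product: 16 allyl (2R,3R)-2-{2-(allyloxy)-4-[(1E)-3-({(2R)-1-(allyloxy)-3-[3,4-bis(allyloxy)phenyl]-1-oxopropan-2-yl}oxy)-3-oxoprop-1-en-1-yl]phenoxy}-3-[3,4-bis(allyloxy)phenyl]-3-hydroxypropanoate
Conditions: LiCl (1.5 equiv), iPr2NEt (1.3 equiv), MeCN, rt
Reagents that add atoms: none
Why: Horner–Wadsworth–Emmons olefination under Masamune–Roush conditions, giving the (E)-cinnamate from the stabilised phosphonate with an amine too weak to enolise C2 or the danshensu α-position; the C3 hydroxyl is left free because an acyl or carbonate group there would become a β-leaving group for E1cB elimination.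

**Step 12**
Reactants: 16 allyl (2R,3R)-2-{2-(allyloxy)-4-[(1E)-3-({(2R)-1-(allyloxy)-3-[3,4-bis(allyloxy)phenyl]-1-oxopropan-2-yl}oxy)-3-oxoprop-1-en-1-yl]phenoxy}-3-[3,4-bis(allyloxy)phenyl]-3-hydroxypropanoate
Product: 17 (2R,3R)-2-{4-[(1E)-3-{[(1R)-1-carboxy-2-(3,4-dihydroxyphenyl)ethyl]oxy}-3-oxoprop-1-en-1-yl]-2-hydroxyphenoxy}-3-(3,4-dihydroxyphenyl)-3-hydroxypropanoic acid (CNP0159428.1)
Conditions: Pd(PPh3)4 (10 mol%), morpholine (20 equiv), THF, rt, argon; then aq. HCl; reversed-phase chromatography
Reagents that add atoms: none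
Why: Tsuji–Trost deallylation in which zerovalent palladium ionises the two allyl esters and five aryl allyl ethers to π-allyl complexes that morpholine captures irreversibly, under conditions that should leave the cinnamate alkene, the ester linkage and the three stereocentres alone.

**Compound list**
1 | 3',4'-dihydroxyacetophenone | CC(=O)c1ccc(O)c(O)c1 | starting material
2 | 3',4'-bis(allyloxy)acetophenone | CC(=O)c1ccc(OCC=C)c(OCC=C)c1 | intermediate
3 | diallyl carbonate | C=CCOC(=O)OCC=C | starting material
4 | allyl 3-[3,4-bis(allyloxy)phenyl]-3-oxopropanoate | C=CCOC(=O)CC(=O)c1ccc(OCC=C)c(OCC=C)c1 | intermediate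
5 | allyl 3-[3,4-bis(allyloxy)phenyl]-2-chloro-3-oxopropanoate (racemic) | C=CCOC(=O)C(Cl)C(=O)c1ccc(OCC=C)c(OCC=C)c1 | intermediate
6 | 3,4-dihydroxybenzaldehyde | O=Cc1ccc(O)c(O)c1 | starting material
7 | 3-(allyloxy)-4-hydroxybenzaldehyde | O=Cc1ccc(O)c(OCC=C)c1 | intermediate
8 | 2-(allyloxy)-4-(5,5-dimethyl-1,3-dioxan-2-yl)phenol | Oc1ccc(C2OCC(C)(C)CO2)cc1OCC=C | intermediate
9 | allyl 2-[2-(allyloxy)-4-(5,5-dimethyl-1,3-dioxan-2-yl)phenoxy]-3-[3,4-bis(allyloxy)phenyl]-3-oxopropanoate (racemic) | C=CCOC(=O)C(Oc1ccc(C2OCC(C)(C)CO2)cc1OCC=C)C(=O)c1ccc(OCC=C)c(OCC=C)c1 | intermediate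
10 | allyl (2R,3R)-2-[2-(allyloxy)-4-(5,5-dimethyl-1,3-dioxan-2-yl)phenoxy]-3-[3,4-bis(allyloxy)phenyl]-3-hydroxypropanoate | C=CCOC(=O)[C@H](Oc1ccc(C2OCC(C)(C)CO2)cc1OCC=C)[C@H](O)c1ccc(OCC=C)c(OCC=C)c1 | intermediate
11 | allyl (2R,3R)-2-[2-(allyloxy)-4-formylphenoxy]-3-[3,4-bis(allyloxy)phenyl]-3-hydroxypropanoate | C=CCOC(=O)[C@H](Oc1ccc(C=O)cc1OCC=C)[C@H](O)c1ccc(OCC=C)c(OCC=C)c1 | intermediate
12 | (R)-danshensu, (2R)-3-(3,4-dihydroxyphenyl)-2-hydroxypropanoic acid | O[C@H](Cc1ccc(O)c(O)c1)C(=O)O | starting material
13 | allyl (2R)-3-[3,4-bis(allyloxy)phenyl]-2-hydroxypropanoate | C=CCOC(=O)[C@H](O)Cc1ccc(OCC=C)c(OCC=C)c1 | intermediate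
14 | diethylphosphonoacetic acid | CCOP(=O)(OCC)CC(=O)O | starting material
15 | allyl (2R)-3-[3,4-bis(allyloxy)phenyl]-2-{[2-(diethoxyphosphoryl)acetyl]oxy}propanoate | CCOP(=O)(OCC)CC(=O)O[C@H](Cc1ccc(OCC=C)c(OCC=C)c1)C(=O)OCC=C | intermediate
16 | allyl (2R,3R)-2-{2-(allyloxy)-4-[(1E)-3-({(2R)-1-(allyloxy)-3-[3,4-bis(allyloxy)phenyl]-1-oxopropan-2-yl}oxy)-3-oxoprop-1-en-1-yl]phenoxy}-3-[3,4-bis(allyloxy)phenyl]-3-hydroxypropanoate | C=CCOC(=O)[C@H](Oc1ccc(/C=C/C(=O)O[C@H](Cc2ccc(OCC=C)c(OCC=C)c2)C(=O)OCC=C)cc1OCC=C)[C@H](O)c1ccc(OCC=C)c(OCC=C)c1 | intermediate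
17 | (2R,3R)-2-{4-[(1E)-3-{[(1R)-1-carboxy-2-(3,4-dihydroxyphenyl)ethyl]oxy}-3-oxoprop-1-en-1-yl]-2-hydroxyphenoxy}-3-(3,4-dihydroxyphenyl)-3-hydroxypropanoic acid (CNP0159428.1) | O=C(/C=C/c1ccc(O[C@@H](C(=O)O)[C@H](O)c2ccc(O)c(O)c2)c(O)c1)O[C@H](Cc1ccc(O)c(O)c1)C(=O)O | target

**Step count**
Total: 12 steps. Longest linear sequence: 8 steps (steps 1, 2, 3, 6, 7, 8, 11, 12, from 1 to 17).

**Steps most likely to fail**

1. Step 7. No variant of the panel may accept the bulky diaryl substrate at a useful rate, reduction may outrun C2 epimerisation, or the wrong C2 enantiomer or carbonyl face may be taken, so the (2R,3R) isomer would not be obtained pure. The fallback replaces the dynamic resolution by a classical one, sets out from 9 and comes back at 10. NaBH4 in MeOH/THF at −20 °C should reduce 9 to allyl 2-[2-(allyloxy)-4-(5,5-dimethyl-1,3-dioxan-2-yl)phenoxy]-3-[3,4-bis(allyloxy)phenyl]-3-hydroxypropanoate as the mixture of its four stereoisomers F1. The anti racemate would be separated from the syn racemate on silica gel and then split into its enantiomers by preparative chromatography on an amylose tris(3,5-dimethylphenylcarbamate) stationary phase, the (2R,3R) enantiomer being 10. The unwanted stereoisomers could be reoxidised to 9 with Dess–Martin periodinane and recycled.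

2. Step 6. The chloride 5 is itself an acid and may sit as an unreactive enolate, the phenoxide may attack chlorine instead of carbon, or the enolate may self-condense, so the C2–O bond would not form cleanly. The fallback makes the C2–C3 bond instead, sets out from 8 (and from 6 for the aldehyde partner) and comes back at 9; it also bypasses step 3. Alkylation of 8 with allyl bromoacetate (K2CO3, acetone) should give allyl 2-[2-(allyloxy)-4-(5,5-dimethyl-1,3-dioxan-2-yl)phenoxy]acetate F2. Its lithium enolate (LiN(SiMe3)2, THF, −78 °C) would add to 3,4-bis(allyloxy)benzaldehyde F3, made from 6 with allyl bromide and K2CO3 in DMF, to give the aldol as the hydroxy ester stereoisomer mixture F1. Oxidation of the carbinol with Dess–Martin periodinane and NaHCO3 in CH2Cl2 would then give 9.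

3. Step 11. Addition of the phosphonate anion to the electron-rich aldehyde may be slow, leaving the β-hydroxy-α-aryloxy ester exposed to amine base long enough for retro-aldol cleavage, C2 epimerisation or racemisation at the danshensu centre. The fallback is a base-free Wittig olefination that sets out from 13 and comes back at 16. Acylation of 13 with bromoacetyl bromide and pyridine in CH2Cl2 should give allyl (2R)-3-[3,4-bis(allyloxy)phenyl]-2-[(2-bromoacetyl)oxy]propanoate F4. Triphenylphosphine in toluene would convert it into the phosphonium bromide, {2-[(2R)-1-(allyloxy)-3-[3,4-bis(allyloxy)phenyl]-1-oxopropan-2-yl]oxy-2-oxoethyl}triphenylphosphonium bromide F5. Brief shaking with aq. Na2CO3 in CH2Cl2 would give the stabilised ylide, allyl (2R)-3-[3,4-bis(allyloxy)phenyl]-2-{[2-(triphenyl-λ5-phosphanylidene)acetyl]oxy}propanoate F6. Heating F6 with 11 in toluene at 60–80 °C should give the (E)-cinnamate 16 without added base.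

**Further compounds**
F1 | step 7 | allyl 2-[2-(allyloxy)-4-(5,5-dimethyl-1,3-dioxan-2-yl)phenoxy]-3-[3,4-bis(allyloxy)phenyl]-3-hydroxypropanoate, mixture of the four stereoisomers | C=CCOC(=O)C(Oc1ccc(C2OCC(C)(C)CO2)cc1OCC=C)C(O)c1ccc(OCC=C)c(OCC=C)c1
F2 | step 6 | allyl 2-[2-(allyloxy)-4-(5,5-dimethyl-1,3-dioxan-2-yl)phenoxy]acetate | C=CCOC(=O)COc1ccc(C2OCC(C)(C)CO2)cc1OCC=C
F3 | step 6 | 3,4-bis(allyloxy)benzaldehyde | O=Cc1ccc(OCC=C)c(OCC=C)c1
F4 | step 11 | allyl (2R)-3-[3,4-bis(allyloxy)phenyl]-2-[(2-bromoacetyl)oxy]propanoate | O=C(CBr)O[C@H](Cc1ccc(OCC=C)c(OCC=C)c1)C(=O)OCC=C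
F5 | step 11 | {2-[(2R)-1-(allyloxy)-3-[3,4-bis(allyloxy)phenyl]-1-oxopropan-2-yl]oxy-2-oxoethyl}triphenylphosphonium bromide | O=C(C[P+](c1ccccc1)(c1ccccc1)c1ccccc1)O[C@H](Cc1ccc(OCC=C)c(OCC=C)c1)C(=O)OCC=C.[Br-]
F6 | step 11 | allyl (2R)-3-[3,4-bis(allyloxy)phenyl]-2-{[2-(triphenyl-λ5-phosphanylidene)acetyl]oxy}propanoate | O=C(C=P(c1ccccc1)(c1ccccc1)c1ccccc1)O[C@H](Cc1ccc(OCC=C)c(OCC=C)c1)C(=O)OCC=C
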